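**Retrosynthetic overview**

- Paratocarpin G (17, trans-2R,3R) ⇒ aryl cinnamate 14 by a photo-Fries O→C acyl shift that makes the aryl–C(=O) bond. 14 ⇒ acid 12 + 2-prenylresorcinol 5; the ester is a tether that the key step consumes, and its oxygen becomes the 2′-OH.
- Enabling feature: ring A is a 2-substituted resorcinol. C2 is blocked by the prenyl group, and C4 and C6 are equivalent, each ortho to one oxygen and para to the other. Only one monoester can exist, and ortho and para acyl migration give the same ketone.
- 12 ⇒ bromide 11 (Heck, acrylic acid). 11 ⇒ threo epoxy alcohol 9 by 5-exo-tet phenoxide opening with inversion at C2. 9 ⇒ (S)-allylic alcohol 8 (hydroxyl-directed epoxidation under allylic 1,3-strain) ⇒ aldehyde 7 (catalytic asymmetric alkenylzinc addition).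
- 5 ⇒ resorcinol by directed ortho-metalation and prenylation.
- Ring order: both benzene rings are bought; the dihydrofuran ring is the only ring formed (step 7); the key step closes no ring.

Key step: step 10

Remark: the SMILES is read as the trans-(2R,3R)-dihydrobenzofuranol; simple reagents are given by name and SMILES in the step where they are used and carry no compound number.

**Route**

Step 1
Reactants: 1 resorcinol
Product: 2 1,3-bis(methoxymethoxy)benzene
Conditions: MOMCl, i-Pr2NEt, CH2Cl2, 0 °C → rt
Reagents that add atoms: chloromethyl methyl ether (MOMCl) COCCl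
Why: Williamson-type O-alkylation of both phenols gives the bis-MOM ether, whose two acetal oxygens are the directing groups for the next step.

Step 2
Reactants: 2 1,3-bis(methoxymethoxy)benzene
Product: 4 1,3-bis(methoxymethoxy)-2-(3-methylbut-2-en-1-yl)benzene, via 2,6-bis(methoxymethoxy)phenyllithium 3 (not isolated)
Conditions: n-BuLi, THF, 0 °C → rt; then CuBr·SMe2 (10 mol%), prenyl bromide, −78 °C → rt
Reagents that add atoms: prenyl bromide (1-bromo-3-methylbut-2-ene) CC(C)=CCBr; n-butyllithium CCCC[Li] (supplies only the lithium of 3)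
Why: Directed ortho-metalation: the two OMOM groups direct lithiation cooperatively to C2 between them, and copper-catalysed allylic substitution at the primary carbon of prenyl bromide should give the linear prenyl arene.

Step 3
Reactants: 4 1,3-bis(methoxymethoxy)-2-(3-methylbut-2-en-1-yl)benzene
Product: 5 2-(3-methylbut-2-en-1-yl)benzene-1,3-diol (2-prenylresorcinol)
Conditions: HCl (cat.), MeOH, 40 °C, stopped at full conversion
Reagents that add atoms: none
Why: Acid-catalysed acetal exchange (MOM cleavage) in methanol, run mild and short so that the prenyl alkene is not protonated and closed onto the neighbouring phenol.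

Step 4
Reactants: 6 5-bromo-2-hydroxybenzaldehyde
Product: 7 5-bromo-2-[(tert-butyldimethylsilyl)oxy]benzaldehyde
Conditions: TBSCl, imidazole, DMF, rt
Reagents that add atoms: tert-butyldimethylsilyl chloride (TBSCl) CC(C)(C)[Si](C)(C)Cl
Why: Imidazole-promoted silylation of the phenol gives an ether that should survive the organozinc reagent and the peracid and is cleaved by fluoride under non-acidic conditions.

Step 5
Reactants: 7 5-bromo-2-[(tert-butyldimethylsilyl)oxy]benzaldehyde
Product: 8 (1S)-1-{5-bromo-2-[(tert-butyldimethylsilyl)oxy]phenyl}-3-methylbut-2-en-1-ol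
Conditions: (Me2C=CH)2Zn (salt-free, pre-formed from Me2C=CHMgBr), (−)-MIB (5 mol%), toluene/hexane, 0 °C; aq NH4Cl
Reagents that add atoms: bis(2-methylprop-1-en-1-yl)zinc CC(C)=C[Zn]C=C(C)C
Why: Amino-alcohol-catalysed enantioselective 1,2-addition of an alkenylzinc to an aromatic aldehyde; the (−)-MIB–zinc chelate should deliver the alkenyl group to the Si face, which sets the carbinol carbon (the later C3 of the dihydrobenzofuran) as S.

Step 6
Reactants: 8 (1S)-1-{5-bromo-2-[(tert-butyldimethylsilyl)oxy]phenyl}-3-methylbut-2-en-1-ol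
Product: 9 (R)-{5-bromo-2-[(tert-butyldimethylsilyl)oxy]phenyl}[(2S)-3,3-dimethyloxiran-2-yl]methanol
Conditions: mCPBA, NaHCO3 (buffer), CH2Cl2, 0 °C
Reagents that add atoms: 3-chloroperoxybenzoic acid (mCPBA) OOC(=O)c1cccc(Cl)c1
Why: Hydroxyl-directed Prilezhaev (Henbest) epoxidation: allylic 1,3-strain from the cis-methyl group holds the carbinol hydrogen in the alkene plane, so the hydrogen-bonded peracid attacks the face syn to OH and should give the threo epoxy alcohol, which sets the oxirane CH as S.

Step 7
Reactants: 9 (R)-{5-bromo-2-[(tert-butyldimethylsilyl)oxy]phenyl}[(2S)-3,3-dimethyloxiran-2-yl]methanol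
Product: 11 (2R,3R)-5-bromo-2-(2-hydroxypropan-2-yl)-2,3-dihydro-1-benzofuran-3-ol, via free phenol epoxy alcohol 10 (not isolated)
Conditions: TBAF, THF, 0 °C → rt; H2O work-up
Reagents that add atoms: none
Why: Fluoride desilylation unmasks the phenoxide, which opens the oxirane by 5-exo-tet SN2 attack at the less substituted carbon (favoured under basic conditions over 6-endo attack at the quaternary carbon); inversion at that carbon turns the threo epoxy alcohol into the trans-(2R,3R) ring and releases the tertiary alcohol.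

Step 8
Reactants: 11 (2R,3R)-5-bromo-2-(2-hydroxypropan-2-yl)-2,3-dihydro-1-benzofuran-3-ol
Product: 12 (2E)-3-[(2R,3R)-3-hydroxy-2-(2-hydroxypropan-2-yl)-2,3-dihydro-1-benzofuran-5-yl]prop-2-enoic acid
Conditions: acrylic acid, Pd(OAc)2 (5 mol%), P(o-tol)3 (10 mol%), Et3N, DMF, 90 °C; then cold aq citric acid (pH 4)
Reagents that add atoms: acrylic acid C=CC(=O)O
Why: Mizoroki–Heck reaction of the aryl bromide with acrylic acid; syn insertion and syn β-hydride elimination should give the E-cinnamic acid, and the free alcohols are tolerated under the basic conditions.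

Step 9
Reactants: 12 (2E)-3-[(2R,3R)-3-hydroxy-2-(2-hydroxypropan-2-yl)-2,3-dihydro-1-benzofuran-5-yl]prop-2-enoic acid; 5 2-(3-methylbut-2-en-1-yl)benzene-1,3-diol
Product: 14 3-hydroxy-2-(3-methylbut-2-en-1-yl)phenyl (2E)-3-[(2R,3R)-3-hydroxy-2-(2-hydroxypropan-2-yl)-2,3-dihydro-1-benzofuran-5-yl]prop-2-enoate, via O-acylisourea 13 (not isolated)
Conditions: 5 (3 equiv), DCC, DMAP (10 mol%), CH2Cl2/THF, 0 °C → rt; excess 5 recovered
Reagents that add atoms: N,N'-dicyclohexylcarbodiimide (DCC) C(=NC1CCCCC1)=NC1CCCCC1 (its atoms stay in 13 only, not in 14)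
Why: Steglich esterification: the phenol, used in excess, should intercept the acylpyridinium faster than the hindered secondary and the tertiary alcohol of the acid, and the symmetry of 5 means only one monoester can form.

Step 10
Reactants: 14 3-hydroxy-2-(3-methylbut-2-en-1-yl)phenyl (2E)-3-[(2R,3R)-3-hydroxy-2-(2-hydroxypropan-2-yl)-2,3-dihydro-1-benzofuran-5-yl]prop-2-enoate
Product: 17 paratocarpin G, via ortho-acyl cyclohexadienone 15 (not isolated), via para-acyl cyclohexadienone 16 (not isolated)
Conditions: hν (300–310 nm, Pyrex), degassed MeCN (2 mM), 20 °C, flow; unreacted 14 recycled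
Reagents that add atoms: none
Why: Excitation of the aryl cinnamate leads to homolysis of the ArO–C(=O) bond in the singlet state; the caged 3-hydroxy-2-prenylphenoxyl/cinnamoyl radical pair recombines at a ring carbon, and the resulting dienone (15 from attack at C6, ortho; 16 from attack at C4, para) enolises to the chelated 2-hydroxyaryl ketone. The closest known reaction type is the photo-Fries rearrangement of aryl cinnamates to 2′-hydroxychalcones and of resorcinol monoesters to 2,4-dihydroxyaryl ketones. No ring is closed and no stereocentre is created; C2 and C3 of the dihydrobenzofuran are remote from the reacting bond and untouched, and the step runs without acid or base, which the prenyl group and the benzylic alcohol require. The step needs C- over O-selectivity and one ring position out of several, and the substrate secures both: C2 is blocked by the prenyl group, C5 is meta to both oxygens and carries no spin density, and C4 and C6 lead to the same product, so ortho and para migration converge. The α,β-unsaturated acyl radical does not lose CO readily, high dilution suppresses [2+2] dimerisation, Z-ester formed by E/Z photoisomerisation is still a substrate, and the product should be shielded by fast excited-state proton transfer in its O–H···O=C chelate, the E-enone being the thermodynamic form.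

**Compound list**

1 | resorcinol | Oc1cccc(O)c1 | starting material
2 | 1,3-bis(methoxymethoxy)benzene | COCOc1cccc(OCOC)c1 | intermediate
3 | [2,6-bis(methoxymethoxy)phenyl]lithium | [Li]c1c(OCOC)cccc1OCOC | intermediate (not isolated)
4 | 1,3-bis(methoxymethoxy)-2-(3-methylbut-2-en-1-yl)benzene | COCOc1cccc(OCOC)c1CC=C(C)C | intermediate
5 | 2-(3-methylbut-2-en-1-yl)benzene-1,3-diol | CC(C)=CCc1c(O)cccc1O | intermediate
6 | 5-bromo-2-hydroxybenzaldehyde | O=Cc1cc(Br)ccc1O | starting material
7 | 5-bromo-2-[(tert-butyldimethylsilyl)oxy]benzaldehyde | O=Cc1cc(Br)ccc1O[Si](C)(C)C(C)(C)C | intermediate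
8 | (1S)-1-{5-bromo-2-[(tert-butyldimethylsilyl)oxy]phenyl}-3-methylbut-2-en-1-ol | CC(C)=C[C@H](O)c1cc(Br)ccc1O[Si](C)(C)C(C)(C)C | intermediate
9 | (R)-{5-bromo-2-[(tert-butyldimethylsilyl)oxy]phenyl}[(2S)-3,3-dimethyloxiran-2-yl]methanol | O[C@H](c1cc(Br)ccc1O[Si](C)(C)C(C)(C)C)[C@@H]1OC1(C)C | intermediate
10 | 4-bromo-2-{(R)-[(2S)-3,3-dimethyloxiran-2-yl](hydroxy)methyl}phenol (present as its tetrabutylammonium phenoxide) | O[C@H](c1cc(Br)ccc1O)[C@@H]1OC1(C)C | intermediate (not isolated)
11 | (2R,3R)-5-bromo-2-(2-hydroxypropan-2-yl)-2,3-dihydro-1-benzofuran-3-ol | Brc1ccc2c(c1)[C@@H](O)[C@H](C(C)(C)O)O2 | intermediate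
12 | (2E)-3-[(2R,3R)-3-hydroxy-2-(2-hydroxypropan-2-yl)-2,3-dihydro-1-benzofuran-5-yl]prop-2-enoic acid | OC(=O)/C=C/c1ccc2c(c1)[C@@H](O)[C@H](C(C)(C)O)O2 | intermediate
13 | O-acylisourea of 12 with DCC | O=C(/C=C/c1ccc2c(c1)[C@@H](O)[C@H](C(C)(C)O)O2)OC(=NC1CCCCC1)NC1CCCCC1 | intermediate (not isolated)
14 | 3-hydroxy-2-(3-methylbut-2-en-1-yl)phenyl (2E)-3-[(2R,3R)-3-hydroxy-2-(2-hydroxypropan-2-yl)-2,3-dihydro-1-benzofuran-5-yl]prop-2-enoate | CC(C)=CCc1c(O)cccc1OC(=O)/C=C/c1ccc2c(c1)[C@@H](O)[C@H](C(C)(C)O)O2 | intermediate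
15 | 6-acyl-3-hydroxy-2-prenylcyclohexa-2,4-dien-1-one (ortho recombination product; new sp3 carbon unassigned) | CC(C)=CCC1=C(O)C=CC(C(=O)/C=C/c2ccc3c(c2)[C@@H](O)[C@H](C(C)(C)O)O3)C1=O | intermediate (not isolated)
16 | 4-acyl-3-hydroxy-2-prenylcyclohexa-2,5-dien-1-one (para recombination product; new sp3 carbon unassigned) | CC(C)=CCC1=C(O)C(C(=O)/C=C/c2ccc3c(c2)[C@@H](O)[C@H](C(C)(C)O)O3)C=CC1=O | intermediate (not isolated)
17 | paratocarpin G, (2E)-1-[2,4-dihydroxy-3-(3-methylbut-2-en-1-yl)phenyl]-3-[(2R,3R)-3-hydroxy-2-(2-hydroxypropan-2-yl)-2,3-dihydro-1-benzofuran-5-yl]prop-2-en-1-one | CC(C)=CCc1c(O)ccc(C(=O)/C=C/c2ccc3c(c2)[C@@H](O)[C@H](C(C)(C)O)O3)c1O | target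

**Totals**

Total step count: 10. Longest linear sequence: 7 steps (6 → 17, steps 4–10); the arene branch (1 → 5) has 3 steps.

**Steps most likely to fail**

1. Step 10. The O→C acyl transfer may be inefficient: excitation can be drained by E/Z isomerisation of the cinnamate, the radical pair can escape the cage, and the product can undergo secondary photochemistry (E/Z isomerisation, closure to the flavanone). The fallback makes the same bond by polar chemistry and sets out from bromide 11 and arene 4. Heck coupling of 11 with N-methoxy-N-methylacrylamide (Pd(OAc)2, P(o-tol)3, Et3N, DMF, 90 °C) should give the Weinreb amide (2E)-3-[(2R,3R)-3-hydroxy-2-(2-hydroxypropan-2-yl)-2,3-dihydro-1-benzofuran-5-yl]-N-methoxy-N-methylprop-2-enamide F1. Arene 4 is lithiated ortho to one OMOM group (n-BuLi, TMEDA, THF, 0 °C) to give [2,4-bis(methoxymethoxy)-3-(3-methylbut-2-en-1-yl)phenyl]lithium F2, which is added in excess to F1 at −78 °C; the first two equivalents deprotonate the two alcohols and return 4. Collapse of the chelated adduct on work-up should give the protected chalcone (2E)-1-[2,4-bis(methoxymethoxy)-3-(3-methylbut-2-en-1-yl)phenyl]-3-[(2R,3R)-3-hydroxy-2-(2-hydroxypropan-2-yl)-2,3-dihydro-1-benzofuran-5-yl]prop-2-en-1-one F3. Cleavage of the two phenolic MOM ethers with NaHSO4 on silica in CH2Cl2 at room temperature, chosen to spare the prenyl group and the benzylic alcohol, brings the route back at 17.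

2. Step 5. Enantioselectivity may erode through uncatalysed or salt-promoted background addition, and transfer of the hindered trisubstituted alkenyl group may be slow. The fallback sets out from aldehyde 7. Addition of 2-methylprop-1-enylmagnesium bromide (THF, −78 °C) gives racemic 1-{5-bromo-2-[(tert-butyldimethylsilyl)oxy]phenyl}-3-methylbut-2-en-1-ol F4. Sharpless kinetic resolution (Ti(OiPr)4, L-(+)-DIPT, t-BuOOH 0.6 equiv, 4 Å MS, CH2Cl2, −20 °C) should epoxidise the R enantiomer faster, to the erythro epoxy alcohol (S)-{5-bromo-2-[(tert-butyldimethylsilyl)oxy]phenyl}[(2S)-3,3-dimethyloxiran-2-yl]methanol F5, which is separated. The unreacted S alcohol is 8, where the route is rejoined.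

3. Step 9. Chemoselectivity of the acylation may be lost: the activated hydroxy acid can esterify its own secondary alcohol (oligoesters), and the diol can be acylated twice. The fallback makes the ester C–O bond first on the simple fragment and then joins the halves by a Heck reaction; it sets out from diol 5 and bromide 11. Treatment of an excess of 5 with acryloyl chloride (0.3 equiv, Et3N, CH2Cl2, −78 °C) gives 3-hydroxy-2-(3-methylbut-2-en-1-yl)phenyl prop-2-enoate F6. Heck coupling of F6 with 11 under Jeffery conditions (Pd(OAc)2, Bu4NCl, NaHCO3, DMF, 60 °C) should give the E-cinnamate directly and returns to the route at 14.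

**Further compounds**

F1 | step 10 | (2E)-3-[(2R,3R)-3-hydroxy-2-(2-hydroxypropan-2-yl)-2,3-dihydro-1-benzofuran-5-yl]-N-methoxy-N-methylprop-2-enamide | CON(C)C(=O)/C=C/c1ccc2c(c1)[C@@H](O)[C@H](C(C)(C)O)O2
F2 | step 10 | [2,4-bis(methoxymethoxy)-3-(3-methylbut-2-en-1-yl)phenyl]lithium | [Li]c1ccc(OCOC)c(CC=C(C)C)c1OCOC
F3 | step 10 | (2E)-1-[2,4-bis(methoxymethoxy)-3-(3-methylbut-2-en-1-yl)phenyl]-3-[(2R,3R)-3-hydroxy-2-(2-hydroxypropan-2-yl)-2,3-dihydro-1-benzofuran-5-yl]prop-2-en-1-one | COCOc1ccc(C(=O)/C=C/c2ccc3c(c2)[C@@H](O)[C@H](C(C)(C)O)O3)c(OCOC)c1CC=C(C)C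
F4 | step 5 | racemic 1-{5-bromo-2-[(tert-butyldimethylsilyl)oxy]phenyl}-3-methylbut-2-en-1-ol | CC(C)=CC(O)c1cc(Br)ccc1O[Si](C)(C)C(C)(C)C
F5 | step 5 | (S)-{5-bromo-2-[(tert-butyldimethylsilyl)oxy]phenyl}[(2S)-3,3-dimethyloxiran-2-yl]methanol | O[C@@H](c1cc(Br)ccc1O[Si](C)(C)C(C)(C)C)[C@@H]1OC1(C)C
F6 | step 9 | 3-hydroxy-2-(3-methylbut-2-en-1-yl)phenyl prop-2-enoate | C=CC(=O)Oc1cccc(O)c1CC=C(C)C
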